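A ratio of two readings from one flask, late target over early target, is what I carry through these runs.

| flask | starting material | reagent | free catalyst | time |
|---|---|---|---|---|
| Friday's | 50.0 mM | 150 mM | 5.00 mM |  |
| Sunday's | 20.0 mM | 120 mM | 5.00 mM |  |
| Wednesday's | 50.0 mM | 220 mM | 5.00 mM |  |
| Saturday's | 50.0 mM | 150 mM | 10.0 mM |  |
| Tuesday's | 120 mM | 150 mM | 5.00 mM | 36 min |

| run | time / min | [target] / mM |
|---|---|---|
| Friday's run | 2.0 | 3.0 |
| Friday's run | 6.2 | 9.5 |
| Friday's run | 12 | 15.2 |
| Friday's run | 19 | 19.3 |
| Friday's run | 27 | 21.7 |
| Friday's run | 36 | 22.9 |
| Sunday's run | 2.0 | 2.5 |
| Sunday's run | 6.2 | 6.0 |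
| Sunday's run | 12 | 7.4 |
| Sunday's run | 19 | 9.1 |
| Sunday's run | 27 | 9.5 |
| Sunday's run | 36 | 9.2 |
| Wednesday's run | 2.0 | 5.0 |
| Wednesday's run | 6.2 | 10.7 |
| Wednesday's run | 12 | 18.9 |
| Wednesday's run | 19 | 23.6 |
| Wednesday's run | 27 | 27.3 |
| Wednesday's run | 36 | 27.8 |
| Saturday's run | 2.0 | 7.0 |
| Saturday's run | 6.2 | 17.6 |
| Saturday's run | 12 | 26.0 |
| Saturday's run | 19 | 30.9 |
| Saturday's run | 27 | 32.2 |
| Saturday's run | 36 | 32.8 |

(each reading ± 0.5 mM)

- Overall: starting material + reagent -> target, with free catalyst as catalyst.
- Constant volume, constant temperature.
- What is held in complexes is read along with the free species.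
- An order is taken over about fifteen percent of the charge, up and down.

- the exponent of [free catalyst] in the starting rate at the charge of the Friday's run (at the point where two percent of the starting material have become target)
- the exponent of [starting material] in the starting rate at the charge of the Friday's run (at the point where two percent of the starting material have become target) (one fixed amount of target, the same in the runs compared)
- target in the Tuesday's run at 36 min, as a share of the starting material charged

Friday's target at 36 min over its target at 6.2 min, multiplied by that early time, gives 14.9 min, which I call the working time: the minutes a flask would need at its early mean rate to make what it has made by the late reading. The target is the integral of the rate, so late target equals early mean rate times working time. If the rate falls exponentially, the target at a clock time goes as one minus the exponential of minus that time over the lifetime, so the working time rises with the lifetime.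

Saturday's first two readings add up to twice Friday's for twice the free catalyst, so I take the catalyst order as 0.977. Wednesday's reading at 6.2 min against Friday's gives a reagent order of 0.311. With that correction, Sunday's reading against Friday's gives 0.426 in starting material across those two charges, and I expect less at Friday's charge.

Wednesday's working time, 16.1 min, lies near Friday's, so I set reagent aside here. Sunday's, 9.51 min, is shorter. Putting that difference on starting material gives a power of 0.494, hence a reckoned 23.0 min for Tuesday's flask.

Starting material is the limiting reagent in Tuesday's flask. As a loose upper estimate for that flask I take Friday's share, 45.8 %, and as a loose lower one Friday's amount over Tuesday's charge, 19.1 %. To tighten this, Friday's early mean rate, 1.53 mM min⁻¹, times the reckoned working time gives a lower estimate of 29.4 %. Raising that rate by the order across Sunday's and Friday's charges gives 2.22 mM min⁻¹ and an upper estimate of 42.7 %. I commit to the middle, 36.0 %.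

The forecast gives 1 and 0.25 for the orders and 35 % for Tuesday's flask, inside this bracket, holding that “bound substrate seems to protect the catalyst”.

The flask gives 0.99 and 0.31 for the orders, and 34.3 % for Tuesday's flask, inside the bracket.

    free catalyst + starting material ⇌ catalyst-substrate complex, settled at all times (13.20 M⁻¹)
    catalyst-substrate complex + reagent ⇌ ternary complex, settled at all times (24.90 M⁻¹)
    ternary complex → target + free catalyst (0.6480 min⁻¹)
    free catalyst → spent catalyst (0.1290 min⁻¹)
    starting material → decomposed substrate (0.03000 min⁻¹)

Divided by my reckoned early rate of 2.22 mM min⁻¹, Tuesday's result gives a working time of 18.5 min, longer than Friday's 14.9 min. The path from free catalyst to spent catalyst shortens it: the simulated Tuesday run without that path reaches 46.6 % instead of 34.3 %. On the same divisor, that run's working time is 25.1 min.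

The numbers in the tables were computed with made-up constants, noise included.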